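38.4% of the two substrates together still stands at 4.00 min in the south-east run, so this flask is reckoned by the fraction left.

| flask | left-handed substrate | right-handed substrate | partner | free catalyst | remark | time |
|---|---|---|---|---|---|---|
| south-east | 0.10 M | 0.10 M | 0.40 M | 20 mM | run made earlier |  |
| south | 0.15 M | 0.15 M | 0.40 M | 20 mM | run made earlier |  |
| east | 0.20 M | 0.20 M | 0.40 M | 30 mM | run made earlier |  |
| flask | 0.20 M | 0.20 M | 0.400 M | 20 mM |  | 4.0 min |

| run | time / min | left-handed substrate / % | right-handed substrate / % | left-handed product / % |
|---|---|---|---|---|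
| south-east | 0.833 | 26.8 | 28.4 | 27.5 |
| south-east | 1.50 | 24.8 | 24.3 | 31.5 |
| south-east | 2.50 | 21.2 | 21.6 | 34.9 |
| south-east | 3.00 | 20.1 | 21.3 | 36.6 |
| south-east | 4.00 | 18.7 | 19.7 | 38.1 |
| south | 0.833 | 29.2 | 29.8 | 25.5 |
| south | 1.50 | 25.3 | 26.0 | 29.6 |
| south | 2.50 | 22.6 | 22.7 | 32.8 |
| south | 3.00 | 20.8 | 21.8 | 34.5 |
| south | 4.00 | 21.3 | 20.6 | 35.6 |
| east | 0.333 | 31.9 | 33.2 | 21.4 |
| east | 1.00 | 25.9 | 27.2 | 28.7 |
| east | 2.00 | 22.7 | 22.8 | 33.6 |
| east | 3.00 | 22.5 | 22.0 | 34.4 |
| east | 4.00 | 20.2 | 20.1 | 35.5 |

(scatter of a reading: 0.5 percentage points)
- free catalyst is single-handed; left-handed substrate and right-handed substrate are mirror images of each other, charged as a racemate, each of them at the stated concentration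
- reactions considered so far: partner <-> dormant form; partner + free catalyst + right-handed substrate -> free catalyst + right-handed product; left-handed substrate <-> right-handed substrate; partner + free catalyst + left-handed substrate -> free catalyst + left-handed product; 2 free catalyst -> spent catalyst B; partner + free catalyst -> spent catalyst A
- an excess is the difference of the two amounts in percent of their sum
- an excess is below zero if the other one leads
- part of the left-handed substrate and right-handed substrate charged together that has reacted at 4.0 min
- excess of left-handed product over right-handed product in the product at 4.0 min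
- excess of right-handed substrate over left-handed substrate among what is left of the two at 4.0 min

For the next at the bench: both substrates read alike, so they count as one fraction f left; g is the fraction of the partner charge not yet taken into product, dormant form counted with partner, and m the substrate charged per partner charged. With a rate taken as first order in f and in g, the reach Λ is the −ln f a flask attains if g never falls:

g = 1 − m(1 − f), Λ = ln(g/f) / (1 − m), or Λ = 1/f − 1 at m = 1

south-east, m = 0.500: Λ = 1.18

south, m = 0.750, f = 41.9%: Λ = 1.19

The mean, 1.18, belongs to 20 mM of free catalyst, so that charge stays untouched: the east run at 30 mM reads 1.48, more. This flask has m = 1, so by 4.0 min my reckoning gives: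

c = Λ/(1 + Λ) = 54.2%

The forecast, holding that “The reaction stalls, which points to catalyst death”, gave 54.5%, 22.5% and 0.3%.

The flask gives 54.2%, 23.2% and 0.180%.

    partner ⇌ dormant form (K = 0.530, k = 0.0110 s⁻¹)
    partner + free catalyst + right-handed substrate → free catalyst + right-handed product (k = 3.00 L² mol⁻² s⁻¹)
    left-handed substrate ⇌ right-handed substrate (k = 0.0470 s⁻¹)
    partner + free catalyst + left-handed substrate → free catalyst + left-handed product (k = 5.00 L² mol⁻² s⁻¹)
    2 free catalyst → spent catalyst B (k = 1.10 L mol⁻¹ s⁻¹)
    partner + free catalyst → spent catalyst A (k = 0.0130 L mol⁻¹ s⁻¹)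

Its own fraction left gives a reach of 1.18. At 4.00 min the half-life of left-handed substrate by its product step is 14 min, long against 4.0 min, with free catalyst at 6.85% of its charge. That step then uses left-handed substrate at 0.017 of the rate of its passing into right-handed substrate, and the two stand at 22.9% and 23.0%. With 0.24 M of partner, m is 1.67 and the reach, scaled with the partner charge, 0.711; solving for f gives c = 36.1%, and that flask stands at 36.7%.

The readings come from a simulation for an exercise; scatter was added.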